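**Retrosynthetic overview**
1. Target 23 is cut at the allylic C–O bond (Mitsunobu) into diol 13 and 4-hydroxy-5-methylcoumarin 22.
2. Diol 13 comes from keto ester 11 (C=O to C=CH2, enoate to CH2OH); 11 comes from exo-methylene enone 7 and silyl dienolate 9 by a vinylogous Mukaiyama–Michael addition, with the side-chain ring carbon set by protonation.
3. Enone 7 arises by a ring-expanding 1,2-shift of ethynyl carbinol 6 (cyclopentanol to cyclohexanone, the quaternary carbon migrates); 6 comes from ketone 4 and ethynyl Grignard 5.
4. Ketone 4 comes from desymmetrising reduction of 2,2-dimethylcyclopentane-1,3-dione 2 (sets the carbinol centre), made from dione 1.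
5. Coumarin 22: arene by annulation of methyl acetoacetate with crotonaldehyde and aromatisation, then lactone closure. Ring order: cyclopentane (bought), then cyclohexane (ring expansion); separately benzene, then pyranone.

Assumption: 5 is used as its commercial THF solution, and 6 is carried on as the mixture of carbinol epimers because that centre becomes the carbonyl carbon in step 5.

**Step 1**
Reactants: 1 2-methylcyclopentane-1,3-dione
Product: 2 2,2-dimethylcyclopentane-1,3-dione
Conditions: MeI, KOH, H2O–dioxane, reflux
Reagents that add atoms: iodomethane, CI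
Why: C-alkylation of the stabilised 1,3-dione enolate with the small electrophile MeI (enolate alkylation) builds the quaternary carbon; no stereocentre is formed.

**Step 2**
Reactants: 2 2,2-dimethylcyclopentane-1,3-dione
Product: 3 (3S)-3-hydroxy-2,2-dimethylcyclopentan-1-one
Conditions: baker's yeast, sucrose, H2O, 30 °C
Reagents that add atoms: none
Why: Whole-cell enzymatic desymmetrising ketone reduction of the prochiral dione reduces one carbonyl only and gives the (S)-ketol in high ee, which becomes the carbinol stereocentre of the target.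

**Step 3**
Reactants: 3 (3S)-3-hydroxy-2,2-dimethylcyclopentan-1-one
Product: 4 (1S)-2,2-dimethyl-3-oxocyclopentyl pivalate
Conditions: PivCl, pyridine, DMAP (cat.), CH2Cl2, 0 → 40 °C
Reagents that add atoms: pivaloyl chloride, CC(C)(C)C(Cl)=O
Why: DMAP-catalysed acylation gives a hindered ester that survives steps 4–8 and falls off in step 9; the quaternary α-carbon rules out β-elimination and the stereocentre is untouched.

**Step 4**
Reactants: 4 (1S)-2,2-dimethyl-3-oxocyclopentyl pivalate; 5 ethynylmagnesium bromide
Product: 6 (1S)-3-ethynyl-3-hydroxy-2,2-dimethylcyclopentyl pivalate (both C-3 epimers)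
Conditions: 5 (2 equiv), CeCl3, THF, −78 → 0 °C; H2O work-up
Reagents that add atoms: none
Why: Cerium-mediated 1,2-addition of the acetylide to the hindered, enolisable ketone (nucleophilic carbonyl addition) leaves the pivalate alone; the new carbinol centre need not be controlled because it is destroyed in step 5.

**Step 5**
Reactants: 6 (1S)-3-ethynyl-3-hydroxy-2,2-dimethylcyclopentyl pivalate
Product: 7 (1S)-2,2-dimethyl-3-methylidene-4-oxocyclohexyl pivalate
Conditions: LAuCl (5 mol%; L = biaryl phosphine with a remote basic amide arm), NaBArF4 (5 mol%), 4 Å MS, 1,2-dichloroethane, 60 °C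
Reagents that add atoms: none
Why: Proposed new method: cationic Au(I) π-activation of the ethynyl group lets the antiperiplanar, fully substituted ring carbon shift from the carbinol carbon to the internal alkyne carbon (semipinacol-type ring expansion) while the ligand's amide arm takes the hydroxyl proton and returns it to the vinyl–gold carbon, giving the 2-methylidenecyclohexanone; the closest known reaction is the Au(I)-catalysed ring expansion of 1-alkynylcyclobutanols and -cyclopropanols, not shown for an unstrained cyclopentanol, and here the missing ring strain is replaced by the high migratory aptitude of the quaternary carbon, relief of congestion between the two vicinal fully substituted carbons, base assistance in the transition state and the strongly exergonic change from C≡C/C–OH to C=C/C=O; anhydrous conditions suppress hydration and Meyer–Schuster paths, and the pivalate-bearing stereocentre is not touched.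

**Step 6**
Reactants: 8 methyl 3-methylbut-2-enoate
Product: 9 1-methoxy-3-methyl-1-(trimethylsilyloxy)buta-1,3-diene
Conditions: LDA, THF, −78 °C; TMSCl, −78 °C → rt; distillation
Reagents that add atoms: chlorotrimethylsilane, C[Si](C)(C)Cl
Why: γ-Deprotonation of the enoate gives the extended enolate, which TMSCl traps on oxygen (silyl dienol ether formation); no stereocentre is formed.

**Step 7**
Reactants: 7 (1S)-2,2-dimethyl-3-methylidene-4-oxocyclohexyl pivalate; 9 1-methoxy-3-methyl-1-(trimethylsilyloxy)buta-1,3-diene
Product: 11 methyl (2E)-5-[(1S,3S)-2,2-dimethyl-6-oxo-3-(pivaloyloxy)cyclohexyl]-3-methylpent-2-enoate, via silyl enol ether 10 (not isolated)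
Conditions: TMSOTf (10 mol%), CH2Cl2, −78 °C; then 1 M HCl, THF, −40 → 0 °C
Reagents that add atoms: none
Why: Vinylogous Mukaiyama–Michael addition: the dienolate attacks the unhindered exocyclic CH2 through its γ-carbon in the open s-trans arrangement, which gives the (E)-enoate, and the silyl enol ether is then protonated kinetically and axially on the face anti to the pseudo-axial ring methyl and the pivalate (syn to the carbinol C–H), which places the side chain cis to the oxygen substituent as in the target.

**Step 8**
Reactants: 11 methyl (2E)-5-[(1S,3S)-2,2-dimethyl-6-oxo-3-(pivaloyloxy)cyclohexyl]-3-methylpent-2-enoate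
Product: 12 methyl (2E)-5-[(1R,3S)-2,2-dimethyl-6-methylidene-3-(pivaloyloxy)cyclohexyl]-3-methylpent-2-enoate
Conditions: Zn, CH2Br2, TiCl4, THF–CH2Cl2, 0 °C → rt
Reagents that add atoms: dibromomethane, BrCBr
Why: Takai–Lombardo methylenation uses a non-basic Zn/Ti methylene reagent that converts the hindered ketone to the exocyclic alkene without enolising the adjacent stereocentre and leaves both esters intact; the centre then becomes allylic and configurationally fixed.

**Step 9**
Reactants: 12 methyl (2E)-5-[(1R,3S)-2,2-dimethyl-6-methylidene-3-(pivaloyloxy)cyclohexyl]-3-methylpent-2-enoate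
Product: 13 (1S,3R)-3-[(3E)-5-hydroxy-3-methylpent-3-en-1-yl]-2,2-dimethyl-4-methylidenecyclohexan-1-ol
Conditions: DIBAL-H (6 equiv), CH2Cl2, −78 → 0 °C; Rochelle salt
Reagents that add atoms: none
Why: Hydride reduction with DIBAL-H takes the enoate 1,2 to the (E)-allylic alcohol and cleaves the pivalate in the same operation; no alkene or stereocentre is affected.

**Step 10**
Reactants: 14 methyl acetoacetate; 15 (E)-but-2-enal
Product: 18 methyl 6-methyl-2-oxocyclohex-3-ene-1-carboxylate, via Michael adduct 16 (not isolated), via cyclic aldol 17 (not isolated)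
Conditions: NaOMe (0.1 equiv), MeOH, −10 °C → rt; then HCl (g), MeOH, 0 °C → rt
Reagents that add atoms: none
Why: Robinson-type annulation (Michael addition of the β-keto ester to the enal, intramolecular aldol of the methyl ketone on the aldehyde, dehydration) builds the six-membered ring with the ester between C=O and C–CH3; its stereocentres vanish on aromatisation.

**Step 11**
Reactants: 18 methyl 6-methyl-2-oxocyclohex-3-ene-1-carboxylate
Product: 20 methyl 2-hydroxy-6-methylbenzoate, via bromo keto ester 19 (not isolated)
Conditions: CuBr2 (2.2 equiv), LiBr, MeCN, reflux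
Reagents that add atoms: copper(II) bromide, [Cu+2].[Br-].[Br-] (its bromine is found only in 19)
Why: Oxidative aromatisation: α-bromination of the enolised β-keto ester, loss of HBr and tautomerisation give the phenol, driven by aromaticity.

**Step 12**
Reactants: 20 methyl 2-hydroxy-6-methylbenzoate
Product: 22 4-hydroxy-5-methyl-2H-chromen-2-one, via aryl acetate 21 (not isolated)
Conditions: LiHMDS (1.05 equiv), THF, −78 °C; Ac2O (1.05 equiv), −78 → 0 °C; LiHMDS (2.5 equiv), −78 °C → rt; 1 M HCl
Reagents that add atoms: acetic anhydride, CC(=O)OC(C)=O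
Why: O-Acetylation of the phenoxide followed by attack of the acetate enolate on the neighbouring methyl ester (intramolecular Claisen/Dieckmann condensation) closes the pyranone ring, pulled forward by formation of the stabilised 4-oxidocoumarin anion.

**Step 13**
Reactants: 13 (1S,3R)-3-[(3E)-5-hydroxy-3-methylpent-3-en-1-yl]-2,2-dimethyl-4-methylidenecyclohexan-1-ol; 22 4-hydroxy-5-methyl-2H-chromen-2-one
Product: 23 4-{[(2E)-5-[(1R,3S)-3-hydroxy-2,2-dimethyl-6-methylidenecyclohexyl]-3-methylpent-2-en-1-yl]oxy}-5-methyl-2H-chromen-2-one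
Conditions: PPh3, DIAD, THF, 0 °C → rt
Reagents that add atoms: none
Why: Mitsunobu etherification: the acidic 4-hydroxycoumarin is O-alkylated by SN2 on the activated primary allylic alcohol, while the hindered neopentyl-type secondary alcohol does not react, so no protecting group is needed and no stereocentre is involved.

**Compound list**
1 | 2-methylcyclopentane-1,3-dione | CC1C(=O)CCC1=O | starting material
2 | 2,2-dimethylcyclopentane-1,3-dione | CC1(C)C(=O)CCC1=O | intermediate
3 | (3S)-3-hydroxy-2,2-dimethylcyclopentan-1-one | CC1(C)[C@@H](O)CCC1=O | intermediate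
4 | (1S)-2,2-dimethyl-3-oxocyclopentyl pivalate | CC1(C)[C@@H](OC(=O)C(C)(C)C)CCC1=O | intermediate
5 | ethynylmagnesium bromide | C#C[Mg]Br | starting material
6 | (1S)-3-ethynyl-3-hydroxy-2,2-dimethylcyclopentyl pivalate (both C-3 epimers) | CC1(C)[C@@H](OC(=O)C(C)(C)C)CCC1(O)C#C | intermediate
7 | (1S)-2,2-dimethyl-3-methylidene-4-oxocyclohexyl pivalate | CC1(C)[C@@H](OC(=O)C(C)(C)C)CCC(=O)C1=C | intermediate
8 | methyl 3-methylbut-2-enoate | COC(=O)C=C(C)C | starting material
9 | 1-methoxy-3-methyl-1-(trimethylsilyloxy)buta-1,3-diene | COC(O[Si](C)(C)C)=CC(C)=C | intermediate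
10 | methyl (2E)-5-[(5S)-6,6-dimethyl-5-(pivaloyloxy)-2-(trimethylsilyloxy)cyclohex-1-en-1-yl]-3-methylpent-2-enoate | CC1(C)[C@@H](OC(=O)C(C)(C)C)CCC(O[Si](C)(C)C)=C1CC/C(C)=C/C(=O)OC | intermediate
11 | methyl (2E)-5-[(1S,3S)-2,2-dimethyl-6-oxo-3-(pivaloyloxy)cyclohexyl]-3-methylpent-2-enoate | O=C1CC[C@H](OC(=O)C(C)(C)C)C(C)(C)[C@@H]1CC/C(C)=C/C(=O)OC | intermediate
12 | methyl (2E)-5-[(1R,3S)-2,2-dimethyl-6-methylidene-3-(pivaloyloxy)cyclohexyl]-3-methylpent-2-enoate | C=C1CC[C@H](OC(=O)C(C)(C)C)C(C)(C)[C@@H]1CC/C(C)=C/C(=O)OC | intermediate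
13 | (1S,3R)-3-[(3E)-5-hydroxy-3-methylpent-3-en-1-yl]-2,2-dimethyl-4-methylidenecyclohexan-1-ol | C=C1CC[C@H](O)C(C)(C)[C@@H]1CC/C(C)=C/CO | intermediate
14 | methyl acetoacetate (methyl 3-oxobutanoate) | COC(=O)CC(C)=O | starting material
15 | (E)-but-2-enal (crotonaldehyde) | C/C=C/C=O | starting material
16 | methyl 2-acetyl-3-methyl-5-oxopentanoate | COC(=O)C(C(C)=O)C(C)CC=O | intermediate
17 | methyl 4-hydroxy-6-methyl-2-oxocyclohexane-1-carboxylate | COC(=O)C1C(C)CC(O)CC1=O | intermediate
18 | methyl 6-methyl-2-oxocyclohex-3-ene-1-carboxylate | COC(=O)C1C(C)CC=CC1=O | intermediate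
19 | methyl 1-bromo-6-methyl-2-oxocyclohex-3-ene-1-carboxylate | COC(=O)C1(Br)C(C)CC=CC1=O | intermediate
20 | methyl 2-hydroxy-6-methylbenzoate | COC(=O)c1c(C)cccc1O | intermediate
21 | methyl 2-(acetyloxy)-6-methylbenzoate | COC(=O)c1c(C)cccc1OC(C)=O | intermediate
22 | 4-hydroxy-5-methyl-2H-chromen-2-one | Cc1cccc2oc(=O)cc(O)c12 | intermediate
23 | 4-{[(2E)-5-[(1R,3S)-3-hydroxy-2,2-dimethyl-6-methylidenecyclohexyl]-3-methylpent-2-en-1-yl]oxy}-5-methyl-2H-chromen-2-one | C=C1CC[C@H](O)C(C)(C)[C@@H]1CC/C(C)=C/COc1cc(=O)oc2cccc(C)c12 | target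

**Totals**
Total step count: 13. Longest linear sequence: 9 steps (1, 2, 3, 4, 5, 7, 8, 9, 13).

**Three steps most likely to fail**

Step 5 (the proposed new method). Without ring strain the 1,2-shift may be too slow, and hydration, Meyer–Schuster rearrangement or migration of the CH2 carbon could take over. The fallback uses known chemistry, sets out from ketone 4 and comes back at enone 7. Vinylmagnesium bromide with CeCl3 adds to 4 to give (1S)-3-ethenyl-3-hydroxy-2,2-dimethylcyclopentyl pivalate F1. Hydroxyl-directed epoxidation (VO(acac)2, t-BuOOH) gives (1S)-3-hydroxy-2,2-dimethyl-3-(oxiran-2-yl)cyclopentyl pivalate F2. SnCl4 or BF3·OEt2 in CH2Cl2 at −78 °C then triggers the established semipinacol rearrangement of a 2,3-epoxy alcohol, where epoxide opening drives the same shift of the quaternary ring carbon, and gives the ring-expanded aldol (1S)-3-(hydroxymethyl)-2,2-dimethyl-4-oxocyclohexyl pivalate F3. Mesylation (MsCl, Et3N) gives (1S)-3-[(methanesulfonyloxy)methyl]-2,2-dimethyl-4-oxocyclohexyl pivalate F4, which eliminates with DBU to 7.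

Step 7. The dienolate could attack through its α-carbon, react through the s-cis form to give the (Z)-enoate or a [4+2] adduct, and the protonation could be less face-selective than expected. The fallback sets out from enone 7 and comes back at diol 13; it fixes the alkene geometry by syn-carbometalation of an alkyne instead of by dienolate conformation. TiCl4-mediated conjugate propargylation of 7 with allenyltributylstannane (same kinetic protonation) gives (1S,3S)-3-(but-3-yn-1-yl)-2,2-dimethyl-4-oxocyclohexyl pivalate F5. Takai–Lombardo methylenation gives (1S,3R)-3-(but-3-yn-1-yl)-2,2-dimethyl-4-methylidenecyclohexyl pivalate F6. Zirconium-catalysed carboalumination (Me3Al, Cp2ZrCl2, then n-BuLi and paraformaldehyde) gives (1S,3R)-3-[(3E)-5-hydroxy-3-methylpent-3-en-1-yl]-2,2-dimethyl-4-methylidenecyclohexyl pivalate F7 as the (E)-isomer. DIBAL-H then removes the pivalate to give 13.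

Step 13. The ambident coumarin may give C-3 allylation or the 2-alkoxychromone, or the allylic alcohol may react SN2′. The fallback sets out from coumarin 22 and comes back at target 23; it reverses the roles of nucleophile and electrophile. POCl3 converts 22 into 4-chloro-5-methyl-2H-chromen-2-one F8. The primary sodium alkoxide of 13 (NaH, 1.0 equiv, THF, 0 °C) then displaces chloride at C-4 by addition–elimination to give 23, with oxygen bound only at C-4.

**Further compounds**
F1 | step 5 | (1S)-3-ethenyl-3-hydroxy-2,2-dimethylcyclopentyl pivalate | CC1(C)[C@@H](OC(=O)C(C)(C)C)CCC1(O)C=C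
F2 | step 5 | (1S)-3-hydroxy-2,2-dimethyl-3-(oxiran-2-yl)cyclopentyl pivalate | CC1(C)[C@@H](OC(=O)C(C)(C)C)CCC1(O)C2CO2
F3 | step 5 | (1S)-3-(hydroxymethyl)-2,2-dimethyl-4-oxocyclohexyl pivalate | CC1(C)[C@@H](OC(=O)C(C)(C)C)CCC(=O)C1CO
F4 | step 5 | (1S)-3-[(methanesulfonyloxy)methyl]-2,2-dimethyl-4-oxocyclohexyl pivalate | CC1(C)[C@@H](OC(=O)C(C)(C)C)CCC(=O)C1COS(C)(=O)=O
F5 | step 7 | (1S,3S)-3-(but-3-yn-1-yl)-2,2-dimethyl-4-oxocyclohexyl pivalate | O=C1CC[C@H](OC(=O)C(C)(C)C)C(C)(C)[C@@H]1CCC#C
F6 | step 7 | (1S,3R)-3-(but-3-yn-1-yl)-2,2-dimethyl-4-methylidenecyclohexyl pivalate | C=C1CC[C@H](OC(=O)C(C)(C)C)C(C)(C)[C@@H]1CCC#C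
F7 | step 7 | (1S,3R)-3-[(3E)-5-hydroxy-3-methylpent-3-en-1-yl]-2,2-dimethyl-4-methylidenecyclohexyl pivalate | C=C1CC[C@H](OC(=O)C(C)(C)C)C(C)(C)[C@@H]1CC/C(C)=C/CO
F8 | step 13 | 4-chloro-5-methyl-2H-chromen-2-one | Cc1cccc2oc(=O)cc(Cl)c12
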